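**Strategy**

The hemiketal carbon C3 of the lactone ring (C1, O2, C3, C4, C4a, C8a) is treated as the tetrahedral intermediate of an acyl transfer: cutting C3–C4 turns C1–O2–C3 into a mixed carboxylic anhydride and the benzylic C4 methine with its methyl group into an ortho vinyl group. A chiral bisphosphine copper hydride catalyst hydrocuprates the vinyl arene enantioselectively and the benzylic copper is acylated by the tethered anhydride, which closes the ring, sets C4 and leaves C3 at the lactol level in one operation. The precursor is the mixed anhydride of a 2-vinylbenzoic acid and the O-aroylglycolic acid that carries the second aromatic ring; three benzyl ethers are removed at the end.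

Key step: step 13

Remark: atom numbers (C1, O2, C3, C4, C4a, C5 to C8, C8a) are those of the isochroman-1-one ring of the target, which is (3R,4S). C3 is a hemiketal that epimerises by ring-chain tautomerism, so its configuration is taken to be under thermodynamic control. The sense of induction of the (R) ligand in step 13 is assumed by analogy with other vinyl arenes; the (S) ligand is the remedy if it proves opposite.

**Route**

Step 1
Reactants: 1 methyl 2-hydroxy-4-methoxy-6-methylbenzoate
Product: 2 methyl 2-(benzyloxy)-4-methoxy-6-methylbenzoate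
Conditions: BnBr, K2CO3, DMF, 60 °C
Reagents that add atoms: benzyl bromide, BrCc1ccccc1
Why: Williamson O-benzylation of the hydrogen-bonded salicylate phenol should proceed under carbonate in DMF and masks the future C8 hydroxyl for all later basic and hydride steps.

Step 2
Reactants: 2 methyl 2-(benzyloxy)-4-methoxy-6-methylbenzoate
Product: 3 methyl 6-(benzyloxy)-3-bromo-4-methoxy-2-methylbenzoate
Conditions: NBS, MeCN, 0 °C to rt, dark
Reagents that add atoms: N-bromosuccinimide, O=C1CCC(=O)N1Br
Why: Electrophilic aromatic bromination should go to C5 of 2 (para to the benzyloxy group, ortho to methoxy) and not to the position between the two alkoxy groups, as is usual for 3,5-dialkoxytoluenes.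

Step 3
Reactants: 3 methyl 6-(benzyloxy)-3-bromo-4-methoxy-2-methylbenzoate
Product: 4 methyl 6-(benzyloxy)-4-methoxy-2,3-dimethylbenzoate
Conditions: MeB(OH)2, Pd(OAc)2, SPhos, K3PO4, toluene/H2O, 100 °C
Reagents that add atoms: methylboronic acid, CB(O)O
Why: Suzuki–Miyaura methylation with a bulky biaryl phosphine should couple the di-ortho-substituted aryl bromide and installs the future C5 methyl group.

Step 4
Reactants: 4 methyl 6-(benzyloxy)-4-methoxy-2,3-dimethylbenzoate
Product: 5 8-(benzyloxy)-6-methoxy-5-methylisochroman-1-one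
Conditions: LDA, THF, −78 °C; CH2O (gas, from cracked paraformaldehyde), −78 °C to rt; 1 M HCl
Reagents that add atoms: formaldehyde, C=O
Why: Lateral lithiation of the o-toluate deprotonates only the methyl group ortho to the ester, and hydroxymethylation of this anion followed by lactonisation of the alkoxide onto the ester is the toluate-anion route to 3,4-dihydroisocoumarins.

Step 5
Reactants: 5 8-(benzyloxy)-6-methoxy-5-methylisochroman-1-one
Product: 6 6-(benzyloxy)-2-ethenyl-4-methoxy-3-methylbenzoic acid
Conditions: KOtBu, DMSO, rt; then 1 M HCl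
Reagents that add atoms: none
Why: Deprotonation at the benzylic C4 position expels the carboxylate from C3 in an E1cB-type β-elimination, which opens the lactone to the 2-vinylbenzoic acid and frees the acid without hydrolysing a hindered ester.

Step 6
Reactants: 7 methyl 2,4-dihydroxy-3,6-dimethylbenzoate
Product: 8 methyl 3-formyl-4,6-dihydroxy-2,5-dimethylbenzoate
Conditions: Cl2CHOMe, TiCl4, CH2Cl2, 0 °C to rt; then H2O
Reagents that add atoms: dichloromethyl methyl ether, COC(Cl)Cl; water, O
Why: Rieche formylation can only occur at the single unsubstituted ring carbon, which is ortho to the 4-hydroxyl group and strongly activated.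

Step 7
Reactants: 8 methyl 3-formyl-4,6-dihydroxy-2,5-dimethylbenzoate
Product: 9 methyl 2,4-dihydroxy-3,5,6-trimethylbenzoate
Conditions: Et3SiH, TFA, CH2Cl2, 0 °C to rt
Reagents that add atoms: none
Why: Ionic hydrogenation of an o-hydroxybenzaldehyde passes through the protonated aldehyde and an o-quinone methide, each reduced by the silane, and should take the formyl group down to methyl.

Step 8
Reactants: 9 methyl 2,4-dihydroxy-3,5,6-trimethylbenzoate
Product: 10 methyl 2,4-bis(benzyloxy)-3,5,6-trimethylbenzoate
Conditions: BnBr, K2CO3, Bu4NI (cat.), DMF, 70 °C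
Reagents that add atoms: benzyl bromide, BrCc1ccccc1
Why: Williamson bis-benzylation with iodide catalysis and heating should etherify both hindered phenols, which must be masked before acid chloride formation and copper hydride catalysis.

Step 9
Reactants: 10 methyl 2,4-bis(benzyloxy)-3,5,6-trimethylbenzoate
Product: 11 2,4-bis(benzyloxy)-3,5,6-trimethylbenzoic acid
Conditions: KOH, DMSO/H2O, 100 °C; then 1 M HCl
Reagents that add atoms: potassium hydroxide, [K+].[OH-]
Why: Saponification of the di-ortho-substituted methyl ester needs poorly solvated hydroxide in DMSO at elevated temperature, conditions that benzyl aryl ethers tolerate.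

Step 10
Reactants: 11 2,4-bis(benzyloxy)-3,5,6-trimethylbenzoic acid; 12 tert-butyl bromoacetate
Product: 13 2-tert-butoxy-2-oxoethyl 2,4-bis(benzyloxy)-3,5,6-trimethylbenzoate
Conditions: K2CO3, DMF, rt
Reagents that add atoms: none
Why: SN2 alkylation of the carboxylate by the α-bromo ester builds the hindered aryl ester at the alkyl carbon and so avoids acyl substitution at the shielded carbonyl.

Step 11
Reactants: 13 2-tert-butoxy-2-oxoethyl 2,4-bis(benzyloxy)-3,5,6-trimethylbenzoate
Product: 14 {[2,4-bis(benzyloxy)-3,5,6-trimethylbenzoyl]oxy}acetic acid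
Conditions: TFA/CH2Cl2 (1:4), 0 °C
Reagents that add atoms: none
Why: Acidolysis of the tert-butyl ester with loss of isobutene should be selective at low temperature over the aryl ester and the benzyl ethers.

Step 12
Reactants: 14 {[2,4-bis(benzyloxy)-3,5,6-trimethylbenzoyl]oxy}acetic acid; 6 6-(benzyloxy)-2-ethenyl-4-methoxy-3-methylbenzoic acid
Product: 16 6-(benzyloxy)-2-ethenyl-4-methoxy-3-methylbenzoic {[2,4-bis(benzyloxy)-3,5,6-trimethylbenzoyl]oxy}acetic anhydride, via acid chloride 15 (not isolated)
Conditions: (COCl)2, DMF (cat.), CH2Cl2, 0 °C to rt, evaporate; then 6, Et3N, toluene, −20 to 0 °C; filter, use crude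
Reagents that add atoms: none
Why: Acylation of the carboxylate of 6 by the acid chloride gives a Yamaguchi-type mixed anhydride whose aroyl carbonyl is shielded by two ortho substituents, and any acyloxyketene formed from 15 by the amine would be captured by acid 6 to give the same anhydride.

Step 13
Reactants: 16 6-(benzyloxy)-2-ethenyl-4-methoxy-3-methylbenzoic {[2,4-bis(benzyloxy)-3,5,6-trimethylbenzoyl]oxy}acetic anhydride
Product: 18 [(3R,4S)-8-(benzyloxy)-3-hydroxy-6-methoxy-4,5-dimethyl-1-oxoisochroman-3-yl]methyl 2,4-bis(benzyloxy)-3,5,6-trimethylbenzoate, via O-silyl lactol 17 (not isolated)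
Conditions: Cu(OAc)2 (5 mol%), (R)-DTBM-SEGPHOS (5.5 mol%), (MeO)2MeSiH (1.5 equiv), THF (0.02 M), rt to 40 °C; then pH 7 phosphate buffer
Reagents that add atoms: none
Why: The ligated copper hydride formed from Cu(OAc)2, the bisphosphine and the silane adds across the vinyl group with copper at the benzylic carbon C4 and hydrogen at the terminal carbon (the future C4 methyl), and this benzylic copper attacks the unhindered alkoxyacetyl carbonyl C3 of the tethered anhydride; the resulting copper alkoxide already has the lactol connectivity and is turned over by the silane to the O-silyl lactol 17 (collapse to the ring-opened keto silyl ester would converge on the same lactol at work-up). The closest known reaction type is the copper-hydride-catalysed enantioselective hydroacylation (reductive coupling) of vinyl arenes with carboxylic anhydrides, used here in a ring-closing form on a Yamaguchi-type mixed anhydride. The lactone ring closes by 6-exo-trig attack of C4 on the C3 carbonyl, since attack on C1 would need a four-membered transition state at a di-ortho-substituted aroyl carbon. C4 is set to S by ligand-controlled enantiofacial hydrocupration followed by stereoretentive C–C bond formation, whereas C3 is not set kinetically but should equilibrate through the ring-opened keto acid at work-up to the anomer expected to be most stable, with the 3-hydroxyl axial (anomeric effect) and trans to the pseudoaxial C4 methyl group, which is 3R. The step needs hydrocupration of the twisted, di-ortho-substituted styrene to outrun hydride reduction of the anhydride and needs the ketone not to be reduced further; intramolecular delivery of the electrophile, masking of C3 as the cyclic silyl ketal and a limited charge of silane are relied on for both.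

Step 14
Reactants: 18 [(3R,4S)-8-(benzyloxy)-3-hydroxy-6-methoxy-4,5-dimethyl-1-oxoisochroman-3-yl]methyl 2,4-bis(benzyloxy)-3,5,6-trimethylbenzoate
Product: 19 [(3R,4S)-3,8-dihydroxy-6-methoxy-4,5-dimethyl-1-oxoisochroman-3-yl]methyl 2,4-dihydroxy-3,5,6-trimethylbenzoate
Conditions: H2 (1 atm), Pd/C (10%), EtOAc, rt
Reagents that add atoms: none
Why: Hydrogenolysis of the three aryl benzyl ethers under neutral conditions should leave the lactol, the alkyl benzoate and the epimerisable C4 centre untouched, since no C–O bond other than the benzyl ethers is benzylic.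

**Compound list**

1 | methyl 2-hydroxy-4-methoxy-6-methylbenzoate | COC(=O)c1c(C)cc(OC)cc1O | starting material
2 | methyl 2-(benzyloxy)-4-methoxy-6-methylbenzoate | COC(=O)c1c(C)cc(OC)cc1OCc1ccccc1 | intermediate
3 | methyl 6-(benzyloxy)-3-bromo-4-methoxy-2-methylbenzoate | COC(=O)c1c(C)c(Br)c(OC)cc1OCc1ccccc1 | intermediate
4 | methyl 6-(benzyloxy)-4-methoxy-2,3-dimethylbenzoate | COC(=O)c1c(C)c(C)c(OC)cc1OCc1ccccc1 | intermediate
5 | 8-(benzyloxy)-6-methoxy-5-methylisochroman-1-one | COc1cc(OCc2ccccc2)c2c(c1C)CCOC2=O | intermediate
6 | 6-(benzyloxy)-2-ethenyl-4-methoxy-3-methylbenzoic acid | C=Cc1c(C)c(OC)cc(OCc2ccccc2)c1C(=O)O | intermediate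
7 | methyl 2,4-dihydroxy-3,6-dimethylbenzoate | COC(=O)c1c(C)cc(O)c(C)c1O | starting material
8 | methyl 3-formyl-4,6-dihydroxy-2,5-dimethylbenzoate | COC(=O)c1c(C)c(C=O)c(O)c(C)c1O | intermediate
9 | methyl 2,4-dihydroxy-3,5,6-trimethylbenzoate | COC(=O)c1c(C)c(C)c(O)c(C)c1O | intermediate
10 | methyl 2,4-bis(benzyloxy)-3,5,6-trimethylbenzoate | COC(=O)c1c(C)c(C)c(OCc2ccccc2)c(C)c1OCc1ccccc1 | intermediate
11 | 2,4-bis(benzyloxy)-3,5,6-trimethylbenzoic acid | Cc1c(C)c(OCc2ccccc2)c(C)c(OCc2ccccc2)c1C(=O)O | intermediate
12 | tert-butyl bromoacetate | CC(C)(C)OC(=O)CBr | starting material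
13 | 2-tert-butoxy-2-oxoethyl 2,4-bis(benzyloxy)-3,5,6-trimethylbenzoate | Cc1c(C)c(OCc2ccccc2)c(C)c(OCc2ccccc2)c1C(=O)OCC(=O)OC(C)(C)C | intermediate
14 | {[2,4-bis(benzyloxy)-3,5,6-trimethylbenzoyl]oxy}acetic acid | Cc1c(C)c(OCc2ccccc2)c(C)c(OCc2ccccc2)c1C(=O)OCC(=O)O | intermediate
15 | {[2,4-bis(benzyloxy)-3,5,6-trimethylbenzoyl]oxy}acetyl chloride | Cc1c(C)c(OCc2ccccc2)c(C)c(OCc2ccccc2)c1C(=O)OCC(=O)Cl | intermediate
16 | 6-(benzyloxy)-2-ethenyl-4-methoxy-3-methylbenzoic {[2,4-bis(benzyloxy)-3,5,6-trimethylbenzoyl]oxy}acetic anhydride | C=Cc1c(C)c(OC)cc(OCc2ccccc2)c1C(=O)OC(=O)COC(=O)c1c(C)c(C)c(OCc2ccccc2)c(C)c1OCc1ccccc1 | intermediate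
17 | [(4S)-8-(benzyloxy)-3-{[dimethoxy(methyl)silyl]oxy}-6-methoxy-4,5-dimethyl-1-oxoisochroman-3-yl]methyl 2,4-bis(benzyloxy)-3,5,6-trimethylbenzoate (C3 configuration not fixed at this stage) | COc1cc(OCc2ccccc2)c2c(c1C)[C@H](C)C(O[Si](C)(OC)OC)(COC(=O)c1c(C)c(C)c(OCc3ccccc3)c(C)c1OCc1ccccc1)OC2=O | intermediate
18 | [(3R,4S)-8-(benzyloxy)-3-hydroxy-6-methoxy-4,5-dimethyl-1-oxoisochroman-3-yl]methyl 2,4-bis(benzyloxy)-3,5,6-trimethylbenzoate | COc1cc(OCc2ccccc2)c2c(c1C)[C@H](C)[C@](O)(COC(=O)c1c(C)c(C)c(OCc3ccccc3)c(C)c1OCc1ccccc1)OC2=O | intermediate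
19 | [(3R,4S)-3,8-dihydroxy-6-methoxy-4,5-dimethyl-1-oxoisochroman-3-yl]methyl 2,4-dihydroxy-3,5,6-trimethylbenzoate | COc1cc(O)c2c(c1C)[C@H](C)[C@](O)(COC(=O)c1c(C)c(C)c(O)c(C)c1O)OC2=O | target

**Step count and risks**

Total step count: 14. Longest linear sequence: 9 steps (steps 6 to 14).

Steps most likely to fail:

1. Step 13. Hydrocupration of the twisted, di-ortho-substituted styrene may be too slow, so that hydride reduction or disproportionation of the anhydride, or simple reduction of the vinyl group, takes over; facial selectivity may also be eroded by the two ortho groups. The fallback gives up the ring-closing mode, forms the C3–C4 bond by an enantioconvergent nickel-catalysed reductive acyl cross-coupling and lets the ring close through O2–C3. It sets out from acid 6. Benzylation (BnBr, K2CO3, DMF) should give benzyl 6-(benzyloxy)-4-methoxy-3-methyl-2-vinylbenzoate F1. Markovnikov hydrochlorination (HCl in dioxane, CH2Cl2, 0 °C) should give racemic benzyl 6-(benzyloxy)-2-(1-chloroethyl)-4-methoxy-3-methylbenzoate F2. Coupling of F2 with acid chloride 15 (NiCl2(dme), chiral bis(oxazoline) ligand, Mn powder as zerovalent manganese reductant, DMA/THF, rt) should give benzyl 6-(benzyloxy)-2-[(2S)-4-{[2,4-bis(benzyloxy)-3,5,6-trimethylbenzoyl]oxy}-3-oxobutan-2-yl]-4-methoxy-3-methylbenzoate F3. Hydrogenolysis (H2, Pd/C, EtOAc) would remove all four benzyl groups, and the freed keto acid should close to the lactol, so the fallback comes back to the route at target 19.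

2. Step 12. The mixed anhydride may scramble into the two symmetrical anhydrides under amine or chloride catalysis, and the acyloxyketene derived from 15 may oligomerise before it is captured. The fallback builds the anhydride under neutral conditions without acid chloride or amine. It sets out from acid 14: addition to ethoxyacetylene ([RuCl2(p-cymene)]2 cat., toluene, rt) should give 1-ethoxyvinyl {[2,4-bis(benzyloxy)-3,5,6-trimethylbenzoyl]oxy}acetate F4. Acyl transfer from F4 to acid 6 (toluene, 40 °C) should then give the mixed anhydride, and the fallback comes back to the route at 16.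

3. Step 5. tert-Butoxide may add to the lactone carbonyl instead of removing the benzylic proton, and the styrene carboxylate may oligomerise in the strongly basic medium. The fallback replaces the base-induced elimination by SN2 opening and selenoxide elimination. It sets out from lactone 5: opening at C3 with PhSeNa (from PhSeSePh and NaBH4, DMF, 110 °C; then acid) should give 6-(benzyloxy)-4-methoxy-3-methyl-2-[2-(phenylselanyl)ethyl]benzoic acid F5. Oxidation (H2O2, THF, 0 °C to rt) and syn-elimination of the selenoxide should give the vinyl acid, and the fallback comes back to the route at 6.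

**Further compounds**

F1 | step 13 | benzyl 6-(benzyloxy)-4-methoxy-3-methyl-2-vinylbenzoate | C=Cc1c(C)c(OC)cc(OCc2ccccc2)c1C(=O)OCc1ccccc1
F2 | step 13 | benzyl 6-(benzyloxy)-2-(1-chloroethyl)-4-methoxy-3-methylbenzoate (racemic) | CC(Cl)c1c(C)c(OC)cc(OCc2ccccc2)c1C(=O)OCc1ccccc1
F3 | step 13 | benzyl 6-(benzyloxy)-2-[(2S)-4-{[2,4-bis(benzyloxy)-3,5,6-trimethylbenzoyl]oxy}-3-oxobutan-2-yl]-4-methoxy-3-methylbenzoate | C[C@@H](c1c(C)c(OC)cc(OCc2ccccc2)c1C(=O)OCc1ccccc1)C(=O)COC(=O)c1c(C)c(C)c(OCc2ccccc2)c(C)c1OCc1ccccc1
F4 | step 12 | 1-ethoxyvinyl {[2,4-bis(benzyloxy)-3,5,6-trimethylbenzoyl]oxy}acetate | C=C(OCC)OC(=O)COC(=O)c1c(C)c(C)c(OCc2ccccc2)c(C)c1OCc1ccccc1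
F5 | step 5 | 6-(benzyloxy)-4-methoxy-3-methyl-2-[2-(phenylselanyl)ethyl]benzoic acid | COc1cc(OCc2ccccc2)c(C(=O)O)c(CC[Se]c2ccccc2)c1C
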